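Slowness here sits in the loading of free catalyst by starting material, the rate-limiting step: with the charged catalyst its half-life is 0.712 d, far longer than the 0.103 h in which catalyst intermediate A goes on with the charged coupling partner.

    starting material + free catalyst ⇌ catalyst intermediate A (K1 = 1610 M⁻¹, k1 = 0.00275 M⁻¹ s⁻¹)
    second substrate + free catalyst ⇌ catalyst intermediate B (K2 = 43 M⁻¹, k2 = 0.00636 M⁻¹ s⁻¹)
    starting material + coupling partner → uncatalysed product (k3 = 5.41 × 10⁻⁷ M⁻¹ s⁻¹)
    coupling partner → decomposed reagent (k4 = 2.14 × 10⁻⁶ s⁻¹)
    coupling partner + catalyst intermediate A → free catalyst + target (k5 = 0.00909 M⁻¹ s⁻¹)
    coupling partner + catalyst intermediate B → free catalyst + second product (k6 = 2.99 × 10⁻⁴ M⁻¹ s⁻¹)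

| flask | starting material | second substrate | coupling partner | free catalyst | time | remark |
|---|---|---|---|---|---|---|
| larch | 0.082 M | 0.0410 M (fed, over 2.00 d) | 0.205 M | 4.1 mM | 4.0 d | all but second substrate at the start; second substrate goes in evenly over 2.00 d, the run ends at 4.0 d |
| oak | 0.082 M | 0.0410 M | 0.205 M | 4.1 mM | 4.0 d | everything together in a closed stirred flask, run for 4.0 d |
| maple | 0.082 M | 0.0410 M | 0.205 M (fed, over 2.00 d) | 4.1 mM | 4.0 d | all but coupling partner at the start; coupling partner goes in evenly over 2.00 d, the run ends at 4.0 d |
| alder | 0.082 M | 0.0410 M | 0.205 M | 4.1 mM |  | one stirred flow tank at steady state, fed with the mixture as stated, mean residence time 4.0 d |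

- the set-up with the highest amount of target at the outlet or at the end, in percent of the starting material put in ("none" if the first two lie within 2 percentage points) (larch / oak / maple / alder / none)
- amount of target at the outlet or at the end, in percent of the starting material put in, larch
- amount of target at the outlet or at the end, in percent of the starting material put in, oak
- amount of target at the outlet or at the end, in percent of the starting material put in, maple
- amount of target at the outlet or at the end, in percent of the starting material put in, alder

- the stated concentrations are those of everything mixed, before any reaction; amounts are the same in each set-up
- the feed brings no volume worth counting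
- run time (larch): 4.0 d

Catalyst intermediate A goes on much faster than it falls back, and the uncatalysed path on starting material is much slower than loading, so these constants need little care. What matters is catalyst held as catalyst intermediate B, which forms by binding and leaves by falling back or going on, so the free share is one over one plus the binding rate divided by the two leaving rates, at the charges of oak.

Starting material left then falls exponentially with loading constant, catalyst charge, free share and time. In oak, a loading constant or catalyst charge at half its value costs 24 percentage points of target. A binding equilibrium constant at twice its value costs 8.8 points. The onward constant of catalyst intermediate B at half its value shifts it 2.9 points. So the first two must be known well, the third fairly, the last roughly.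

The free share comes to 44.5% and the count to 1.73: this lifetime count, the run time over the lifetime of starting material at that free share, gives oak 82.3% of target. In larch, second substrate is counted at half its charge during the 2.00 d of feed, so the free share is 61.6% for that time and the count 2.07, giving 87.4%. The gap of 5 points against a margin of 2 points names larch best. Alder, one tank, gets count over one plus count, 63.4%; maple, with coupling partner counted at half its charge during its feed, gets a count of 1.66 and 81.0%.

The forecast, which parts from this reckoning on the best set-up, gave 85% for larch, 84% for oak, 78% for maple and 65% for alder, with best none, holding that “delaying the second substrate gains early rate but loses it later”.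

The flasks give 87.6% in larch, 84.3% in oak, 80.6% in maple and 65.5% in alder, so larch stands highest. In larch the falling back of catalyst intermediate B to second substrate and free catalyst holds the target up: without it the target goes from 87.6% to 66.8%. The 11% of starting material left in larch reads as 2.17 lifetimes, more than the 1.94 read from the 14% in oak. A neighbour of maple with 0.0016 M of free catalyst has maple's count scaled to 0.647, leaving 52.4% of starting material; that flask holds 53.9%.

The numbers are those of an exercise, and the outcome is calculated.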